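30 min is less than one lifetime of L in this flask, so the quick number you asked for comes from counting turnovers.

L 0.050 M; G 0.100 M; time 30 min

- how much J and Q together there is at 30 min, in percent of the L charged
- the change that raises the amount of J and Q together at 30 min, in percent of the L charged most ("none" if none brings more than 2 percentage points) (Thursday's / Friday's / Tuesday's / none)
- amount of J and Q together at 30 min, in percent of the L charged, after Tuesday's

- Thursday's: doubling the amount of G, all else as stated
- Friday's: doubling the dissolution coefficient of step 4, all else as stated
- Tuesday's: doubling the solubility in step 4, all else as stated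

    L + G → J + X (k1 = 0.142 L mol⁻¹ min⁻¹)
    G + D → E + X (k2 = 0.239 L mol⁻¹ min⁻¹)
    G + J → D + X (k3 = 0.0114 L mol⁻¹ min⁻¹)
    Q ⇌ J, rate k4*(cs4 - [J]) while solid is left; crystals form when [J] > cs4 (cs4 = 11 mM, k4 = 1.23 min⁻¹)

L (substrate) meets G (reagent) to give J (mono adduct) and X with the constant 0.142 L mol⁻¹ min⁻¹. While G stands near its charge this step is pseudo-first-order in L, and the run holds

N = 0.142 L mol⁻¹ min⁻¹ × 0.100 M × 30 min = 0.426

lifetimes of L. This N, the turnover count, is rate constant times G times time.

With G held, the part of L used would be

c = 1 − e^(−N) = 34.7%.

But G falls as L is used, and at mid-run it stands at the fraction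

g = 1 − 0.5 c [L]/[G] = 0.913.

So this reckoning gives

y = 1 − e^(−gN) = 32.2%.

Dissolved J has a half-life of 10 h by step 3 alone, with G as charged, which is longer than the run. Q (crystals) is counted with J, so this reckoning has no term for the solubility, and yb comes to 32.2%. Doubling G (Thursday's) doubles N, while doubling the dissolution coefficient 1.23 min⁻¹ (Friday's) or the solubility 11 mM (Tuesday's) leaves N as it is; the pick is Thursday's.

The forecast has y = 31.8%, a little below this reckoning, yb = 31.7% and Thursday's, holding that “crystals simply hold J as Q”.

The simulation gives y = 31.7%, yb = 31.6% and Thursday's, which gains 21 percentage points.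

The forecast stands, and for this flask it means that the main reason for the low y is the time given, against ten times as long: N is below 1. Left for 300 min, the same flask reaches 88.6%, which is 57 points more. In the neighbour flask with 0.17 M of G, the count is N = 0.724 and g = 0.924, which gives 48.8%. That flask stands at 47.5% of J and Q together at 30 min.

The constants are assumed.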